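## Retrosynthetic overview

- The two C5–prenyl bonds, including the quaternary, dearomatising one, come from two aromatic Claisen [3,3] shifts of a bis(1,1-dimethylallyl) ether of a 7-acyl-4,6-dihydroxy-2,3-dihydrobenzofuran.
- The dihydrofuran ring is closed by intramolecular Mitsunobu etherification (inversion) of an (S)-2,3-dihydroxy-3-methylbutyl side chain onto the phenol ortho to the acyl group, with the para-phenol blocked as a silyl ether.
- Side chain and acyl group are placed on tris-MOM phloroglucinol by two successive directed ortho-lithiations (epoxide, then Weinreb amide).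
- The single stereocentre is bought in methyl (S)-glycidate and carried into (S)-2-(oxiran-2-yl)propan-2-ol with MeMgBr.
- Ring order: benzene ring bought, then the dihydrofuran ring (Mitsunobu), then dearomatisation of the carbocycle in the last step.

Assumption: N-methoxy-N,3-dimethylbutanamide (10) is bought as a catalogue reagent, and the target is handled as the single enol tautomer drawn.

## Route

Step 1
Reactants: 1 phloroglucinol (benzene-1,3,5-triol); 2 chloromethyl methyl ether
Product: 3 1,3,5-tris(methoxymethoxy)benzene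
Conditions: NaH (3.6 eq), MOMCl (3.6 eq), DMF, 0 °C → rt
Reagents that add atoms: chloromethyl methyl ether, COCCl
Why: Williamson-type O-alkylation of all three phenoxides by the hard MOM electrophile gives the tris-acetal needed to direct the later lithiations; no stereocentre is involved.

Step 2
Reactants: 4 methyl (2S)-oxirane-2-carboxylate; 5 methylmagnesium bromide
Product: 7 2-[(2S)-oxiran-2-yl]propan-2-ol, via methyl ketone 6 (not isolated)
Conditions: MeMgBr (2.2 eq), THF, −78 → −40 °C; cold aq NH4Cl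
Reagents that add atoms: methylmagnesium bromide, C[Mg]Br
Why: Double Grignard addition to the activated ester is much faster than epoxide opening at low temperature, and the bought stereocentre is not a reacting centre, so (S) is retained.

Step 3
Reactants: 3 1,3,5-tris(methoxymethoxy)benzene; 7 2-[(2S)-oxiran-2-yl]propan-2-ol
Product: 9 (2S)-3-methyl-1-[2,4,6-tris(methoxymethoxy)phenyl]butane-2,3-diol, via aryllithium 8 (not isolated)
Conditions: 3 (2.4 eq), n-BuLi (2.2 eq), THF, 0 °C; then 7 (1.0 eq), BF3·OEt2 (2.0 eq), −78 °C; aq NH4Cl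
Reagents that add atoms: 2-[(2S)-oxiran-2-yl]propan-2-ol, CC(C)(O)[C@@H]1CO1
Why: Directed ortho-metalation between two OMOM groups, then BF3-promoted SN2 opening of the terminal epoxide at its CH2 (one equivalent of aryllithium is spent on the free OH), leaves the stereocentre untouched as (S).

Step 4
Reactants: 9 (2S)-3-methyl-1-[2,4,6-tris(methoxymethoxy)phenyl]butane-2,3-diol; 10 N-methoxy-N,3-dimethylbutanamide
Product: 12 1-{3-[(2S)-2,3-dihydroxy-3-methylbutyl]-2,4,6-tris(methoxymethoxy)phenyl}-3-methylbutan-1-one, via trilithiated diol 11 (not isolated)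
Conditions: n-BuLi (3.3 eq), TMEDA, THF, −20 → 0 °C; then 10 (1.5 eq), −78 → 0 °C; aq NH4Cl
Reagents that add atoms: N-methoxy-N,3-dimethylbutanamide, CC(C)CC(=O)N(C)OC
Why: After O-deprotonation, a second directed ortho-metalation at one of the two equivalent positions flanked by OMOM groups is trapped in a Weinreb ketone synthesis, whose chelated tetrahedral intermediate stops at the ketone.

Step 5
Reactants: 12 1-{3-[(2S)-2,3-dihydroxy-3-methylbutyl]-2,4,6-tris(methoxymethoxy)phenyl}-3-methylbutan-1-one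
Product: 13 1-{3-[(2S)-2,3-dihydroxy-3-methylbutyl]-2,4,6-trihydroxyphenyl}-3-methylbutan-1-one
Conditions: 3 M aq HCl, MeOH, 40 °C
Reagents that add atoms: none
Why: Acid-catalysed acetal methanolysis removes the three MOM groups under conditions too mild to ionise the tertiary alcohol, so diol and stereocentre survive.

Step 6
Reactants: 13 1-{3-[(2S)-2,3-dihydroxy-3-methylbutyl]-2,4,6-trihydroxyphenyl}-3-methylbutan-1-one; 14 chlorotri(propan-2-yl)silane
Product: 15 1-{3-[(2S)-2,3-dihydroxy-3-methylbutyl]-2,6-dihydroxy-4-[tri(propan-2-yl)silyloxy]phenyl}-3-methylbutan-1-one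
Conditions: TIPSCl (1.05 eq), imidazole, DMF, 0 °C
Reagents that add atoms: chlorotri(propan-2-yl)silane, CC(C)[Si](Cl)(C(C)C)C(C)C
Why: Chemoselective O-silylation takes the para-phenol, the most acidic and the only one never held in the ketone hydrogen bond, which blocks the oxygen that would otherwise win the ring closure.

Step 7
Reactants: 15 1-{3-[(2S)-2,3-dihydroxy-3-methylbutyl]-2,6-dihydroxy-4-[tri(propan-2-yl)silyloxy]phenyl}-3-methylbutan-1-one
Product: 17 1-[(2R)-4,6-dihydroxy-2-(2-hydroxypropan-2-yl)-2,3-dihydro-1-benzofuran-7-yl]-3-methylbutan-1-one, via silyl ether 16 (not isolated)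
Conditions: PPh3, DIAD, THF (0.02 M), 0 °C → rt; then TBAF, 0 °C; aq NH4Cl
Reagents that add atoms: none
Why: In this intramolecular Mitsunobu etherification the only free phenol next to the side chain displaces the activated secondary carbinol 5-exo-tet with inversion, turning the bought (S) centre into (R) while the tertiary OH stays inert, and fluoride then cleaves the aryl silyl ether.

Step 8
Reactants: 18 2-methylbut-3-en-2-ol; 19 di-tert-butyl dicarbonate
Product: 21 tert-butyl 2-methylbut-3-en-2-yl carbonate, via lithium alkoxide 20 (not isolated)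
Conditions: n-BuLi (1.0 eq), THF, 0 °C; then Boc2O, 0 °C → rt; aq NH4Cl
Reagents that add atoms: di-tert-butyl dicarbonate, CC(C)(C)OC(=O)OC(=O)OC(C)(C)C
Why: Acylation of the tertiary lithium alkoxide by Boc2O gives the mixed carbonate that serves as the π-allyl precursor.

Step 9
Reactants: 17 1-[(2R)-4,6-dihydroxy-2-(2-hydroxypropan-2-yl)-2,3-dihydro-1-benzofuran-7-yl]-3-methylbutan-1-one; 21 tert-butyl 2-methylbut-3-en-2-yl carbonate
Product: 22 1-[(2R)-2-(2-hydroxypropan-2-yl)-4,6-bis(2-methylbut-3-en-2-yloxy)-2,3-dihydro-1-benzofuran-7-yl]-3-methylbutan-1-one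
Conditions: 21 (3.0 eq), Pd(PPh3)4 (5 mol %), THF, 0 °C
Reagents that add atoms: tert-butyl 2-methylbut-3-en-2-yl carbonate, C=CC(C)(C)OC(=O)OC(C)(C)C
Why: In this Pd(0)-catalysed decarboxylative allylic etherification (Tsuji–Trost) the tert-butoxide released deprotonates both phenols, which attack the more substituted π-allyl terminus at low temperature to give the kinetic tertiary ethers, while the tertiary alcohol is not acidic enough to compete.

Step 10
Reactants: 22 1-[(2R)-2-(2-hydroxypropan-2-yl)-4,6-bis(2-methylbut-3-en-2-yloxy)-2,3-dihydro-1-benzofuran-7-yl]-3-methylbutan-1-one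
Product: 24 (2R)-6-hydroxy-2-(2-hydroxypropan-2-yl)-7-(3-methylbutanoyl)-5,5-bis(3-methylbut-2-en-1-yl)-2,3-dihydro-1-benzofuran-4(5H)-one, via mono-rearranged phenol 23 (not isolated)
Conditions: PhMe (degassed, 0.01 M), 110 °C, Ar
Reagents that add atoms: none
Why: Two consecutive aromatic Claisen [3,3] rearrangements deliver both prenyl groups to C5: the first goes to the only free ortho carbon and re-aromatises, the second is dearomative and ends in the enolised β-triketone/vinylogous ester as thermodynamic sink (shifts to the blocked C3a or C7 are reversible); C5 carries two identical groups, so no stereocentre forms and C2 stays (R).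

## Compound list

1 | phloroglucinol (benzene-1,3,5-triol) | Oc1cc(O)cc(O)c1 | starting material
2 | chloromethyl methyl ether | COCCl | starting material
3 | 1,3,5-tris(methoxymethoxy)benzene | COCOc1cc(OCOC)cc(OCOC)c1 | intermediate
4 | methyl (2S)-oxirane-2-carboxylate | COC(=O)[C@@H]1CO1 | starting material
5 | methylmagnesium bromide | C[Mg]Br | starting material
6 | 1-[(2S)-oxiran-2-yl]ethan-1-one (not isolated) | CC(=O)[C@@H]1CO1 | intermediate
7 | 2-[(2S)-oxiran-2-yl]propan-2-ol | CC(C)(O)[C@@H]1CO1 | intermediate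
8 | [2,4,6-tris(methoxymethoxy)phenyl]lithium (not isolated) | [Li]c1c(OCOC)cc(OCOC)cc1OCOC | intermediate
9 | (2S)-3-methyl-1-[2,4,6-tris(methoxymethoxy)phenyl]butane-2,3-diol | CC(C)(O)[C@@H](O)Cc1c(OCOC)cc(OCOC)cc1OCOC | intermediate
10 | N-methoxy-N,3-dimethylbutanamide | CC(C)CC(=O)N(C)OC | starting material
11 | O,O-dilithio alkoxide of 9, ring-lithiated at C3 (not isolated) | [Li]OC(C)(C)[C@@H](O[Li])Cc1c(OCOC)cc(OCOC)c([Li])c1OCOC | intermediate
12 | 1-{3-[(2S)-2,3-dihydroxy-3-methylbutyl]-2,4,6-tris(methoxymethoxy)phenyl}-3-methylbutan-1-one | CC(C)CC(=O)c1c(OCOC)cc(OCOC)c(C[C@H](O)C(C)(C)O)c1OCOC | intermediate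
13 | 1-{3-[(2S)-2,3-dihydroxy-3-methylbutyl]-2,4,6-trihydroxyphenyl}-3-methylbutan-1-one | CC(C)CC(=O)c1c(O)cc(O)c(C[C@H](O)C(C)(C)O)c1O | intermediate
14 | chlorotri(propan-2-yl)silane | CC(C)[Si](Cl)(C(C)C)C(C)C | starting material
15 | 1-{3-[(2S)-2,3-dihydroxy-3-methylbutyl]-2,6-dihydroxy-4-[tri(propan-2-yl)silyloxy]phenyl}-3-methylbutan-1-one | CC(C)CC(=O)c1c(O)cc(O[Si](C(C)C)(C(C)C)C(C)C)c(C[C@H](O)C(C)(C)O)c1O | intermediate
16 | 1-{(2R)-6-hydroxy-2-(2-hydroxypropan-2-yl)-4-[tri(propan-2-yl)silyloxy]-2,3-dihydro-1-benzofuran-7-yl}-3-methylbutan-1-one (not isolated) | CC(C)CC(=O)c1c(O)cc(O[Si](C(C)C)(C(C)C)C(C)C)c2C[C@H](C(C)(C)O)Oc12 | intermediate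
17 | 1-[(2R)-4,6-dihydroxy-2-(2-hydroxypropan-2-yl)-2,3-dihydro-1-benzofuran-7-yl]-3-methylbutan-1-one | CC(C)CC(=O)c1c(O)cc(O)c2C[C@H](C(C)(C)O)Oc12 | intermediate
18 | 2-methylbut-3-en-2-ol | CC(C)(O)C=C | starting material
19 | di-tert-butyl dicarbonate | CC(C)(C)OC(=O)OC(=O)OC(C)(C)C | starting material
20 | lithium 2-methylbut-3-en-2-olate (not isolated) | [Li]OC(C)(C)C=C | intermediate
21 | tert-butyl 2-methylbut-3-en-2-yl carbonate | C=CC(C)(C)OC(=O)OC(C)(C)C | intermediate
22 | 1-[(2R)-2-(2-hydroxypropan-2-yl)-4,6-bis(2-methylbut-3-en-2-yloxy)-2,3-dihydro-1-benzofuran-7-yl]-3-methylbutan-1-one | CC(C)CC(=O)c1c(OC(C)(C)C=C)cc(OC(C)(C)C=C)c2C[C@H](C(C)(C)O)Oc12 | intermediate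
23 | 1-[(2R)-6-hydroxy-2-(2-hydroxypropan-2-yl)-5-(3-methylbut-2-en-1-yl)-4-(2-methylbut-3-en-2-yloxy)-2,3-dihydro-1-benzofuran-7-yl]-3-methylbutan-1-one (not isolated; drawn for the 6-O ether migrating first, the 4-O-first isomer converges on the same product) | CC(C)CC(=O)c1c(O)c(CC=C(C)C)c(OC(C)(C)C=C)c2C[C@H](C(C)(C)O)Oc12 | intermediate
24 | (2R)-6-hydroxy-2-(2-hydroxypropan-2-yl)-7-(3-methylbutanoyl)-5,5-bis(3-methylbut-2-en-1-yl)-2,3-dihydro-1-benzofuran-4(5H)-one | CC(C)=CCC1(CC=C(C)C)C(=O)C2=C(O[C@@H](C(C)(C)O)C2)C(C(=O)CC(C)C)=C1O | target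

## Step count and risks

Total steps: 10. Longest linear sequence: 8 (steps 1, 3, 4, 5, 6, 7, 9, 10); steps 2 and 8 are side branches.

Most likely to fail:

**Step 10 (double, dearomative Claisen).** The second shift may go to the ring-fusion carbon C3a instead of C5, or the tertiary allyl ethers may lose isoprene on heating. The fallback sets out from 17 and comes back at 24. It replaces the sigmatropic delivery by a polar alkylative dearomatisation: 17 is treated with prenyl bromide (2.3 eq) and NaOMe in MeOH at 0 °C. The phenoxide is first C-alkylated at the carbon between the two oxygens to give 1-[(2R)-4,6-dihydroxy-2-(2-hydroxypropan-2-yl)-5-(3-methylbut-2-en-1-yl)-2,3-dihydro-1-benzofuran-7-yl]-3-methylbutan-1-one F5. Its anion is then alkylated a second time at the same carbon to give 24 directly.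

**Step 7 (Mitsunobu ring closure).** The carbinol is neopentyl-like, so closure may be slow; an epoxide side path would erode the ee, and elimination is possible. The fallback sets out from 12 and comes back at 16. The carbinol is activated as a sulfonate before any phenol is unmasked:
- Selective mesylation of the secondary hydroxyl of 12 (MsCl, Et3N, CH2Cl2, −20 °C; the tertiary OH does not react) gives (2S)-3-hydroxy-3-methyl-1-[2,4,6-tris(methoxymethoxy)-3-(3-methylbutanoyl)phenyl]butan-2-yl methanesulfonate F1.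
- Acidic methanolysis of the MOM ethers gives (2S)-3-hydroxy-3-methyl-1-[2,4,6-trihydroxy-3-(3-methylbutanoyl)phenyl]butan-2-yl methanesulfonate F2.
- Para-silylation (TIPSOTf, 2,6-lutidine, −78 °C) gives (2S)-1-{2,4-dihydroxy-3-(3-methylbutanoyl)-6-[tri(propan-2-yl)silyloxy]phenyl}-3-hydroxy-3-methylbutan-2-yl methanesulfonate F3.
- K2CO3 in acetone closes the ring by phenoxide SN2 displacement with inversion, giving 16, which is desilylated as in the main route.

**Step 9 (bis-O-tert-allylation).** The hydrogen-bonded 6-OH may resist etherification, and Pd may C-allylate C5 or isomerise the ethers. The fallback sets out from 17 and comes back at 22. Both phenols are alkylated with 3-chloro-3-methylbut-1-yne (DBU, CuCl2 cat., MeCN, 0 °C) to give 1-[(2R)-2-(2-hydroxypropan-2-yl)-4,6-bis(2-methylbut-3-yn-2-yloxy)-2,3-dihydro-1-benzofuran-7-yl]-3-methylbutan-1-one F4. Semi-hydrogenation of both alkynes (H2, Lindlar catalyst, quinoline, EtOAc) then gives 22.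

## Further compounds

F1 | step 7 | (2S)-3-hydroxy-3-methyl-1-[2,4,6-tris(methoxymethoxy)-3-(3-methylbutanoyl)phenyl]butan-2-yl methanesulfonate | CC(C)CC(=O)c1c(OCOC)cc(OCOC)c(C[C@H](OS(C)(=O)=O)C(C)(C)O)c1OCOC
F2 | step 7 | (2S)-3-hydroxy-3-methyl-1-[2,4,6-trihydroxy-3-(3-methylbutanoyl)phenyl]butan-2-yl methanesulfonate | CC(C)CC(=O)c1c(O)cc(O)c(C[C@H](OS(C)(=O)=O)C(C)(C)O)c1O
F3 | step 7 | (2S)-1-{2,4-dihydroxy-3-(3-methylbutanoyl)-6-[tri(propan-2-yl)silyloxy]phenyl}-3-hydroxy-3-methylbutan-2-yl methanesulfonate | CC(C)CC(=O)c1c(O)cc(O[Si](C(C)C)(C(C)C)C(C)C)c(C[C@H](OS(C)(=O)=O)C(C)(C)O)c1O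
F4 | step 9 | 1-[(2R)-2-(2-hydroxypropan-2-yl)-4,6-bis(2-methylbut-3-yn-2-yloxy)-2,3-dihydro-1-benzofuran-7-yl]-3-methylbutan-1-one | CC(C)CC(=O)c1c(OC(C)(C)C#C)cc(OC(C)(C)C#C)c2C[C@H](C(C)(C)O)Oc12
F5 | step 10 | 1-[(2R)-4,6-dihydroxy-2-(2-hydroxypropan-2-yl)-5-(3-methylbut-2-en-1-yl)-2,3-dihydro-1-benzofuran-7-yl]-3-methylbutan-1-one | CC(C)CC(=O)c1c(O)c(CC=C(C)C)c(O)c2C[C@H](C(C)(C)O)Oc12
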